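Your vessel holds 20 mM of starting material, 100 mM of second substrate and 2.0 µM of free enzyme, and your hunch is that the rate simply follows the enzyme. I'd put a number on that hunch, then see how far it carries.

in all of them: starting material 20 mM

| run | second substrate | free enzyme | remark |
|---|---|---|---|
| summer | 140 mM | 2 µM | run made earlier |
| dusk | 220 mM | 2 µM | run made earlier |
| flask | 100 mM | 2.0 µM |  |

- summer (time / min: target / %, starting material / %): 2.00: 29, 69; 4.00: 54, 49; 6.00: 72, 26; 8.00: 83, 13; 10.0: 92, 6; 12.0: 100, 2
- dusk (time / min: target / %, starting material / %): 1.00: 17, 83; 1.50: 25, 74; 2.50: 38, 62; 4.00: 54, 46; 8.00: 85, 15; 12.0: 100, 0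

(standard deviation of a reading: 1.5 percentage points)

- no earlier run changes the charge of free enzyme; that part of a forecast is a guess

* factor on the rate of making target when 50% of the starting material are converted if free enzyme is charged twice over
* factor on the rate when 50% of the starting material are converted if free enzyme is charged at 10 µM instead

In the summer run, target climbs from 29% at 2.00 min to 72% at 6.00 min, across the 50% mark. That reads as 1080 min⁻¹: the turnover rate, target made per minute per enzyme charged. The dusk run, between 2.50 min and 4.00 min, reads 1070 min⁻¹, about the same, though it was charged with more second substrate than summer. Multiplied by your enzyme, the turnover rate gives 2.15 mM min⁻¹.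

Now go round once more. If second substrate goes one for one with starting material, c(second substrate) at the mark is 90.0 mM in your flask, lower than the 130 mM of summer, so my rate is an extrapolation. Neither run changed the enzyme, so a fixed turnover rate is my assumption; it gives twice the rate for a double charge and 5.00 times at 10 µM.

The forecast says 2 (1.5 to 2.2) and 5 (2.6 to 5.8), warning that “this order is assumed, not measured”.

The flask gives 1.77 and 3.89.

    starting material + free enzyme ⇌ first complex (K = 19.0 L mol⁻¹, k = 1.70 × 10⁶ L mol⁻¹ s⁻¹)
    first complex → loaded enzyme + first product (k = 290 s⁻¹)
    second substrate + loaded enzyme ⇌ second complex (K = 22.0 L mol⁻¹, k = 3.20 × 10⁵ L mol⁻¹ s⁻¹)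
    second complex → free enzyme + target (k = 77.0 s⁻¹)
    2 second complex ⇌ resting dimer (K = 1.60 × 10⁶ L mol⁻¹, k = 7900 L mol⁻¹ s⁻¹)

At 1.50 min the flask holds 25.2% of the catalyst charged in the resting dimer (each dimer counted as two), a resting state outside the working round. Watch the turnover rate: at 3.88 min, with 50% converted, the flask makes 2.00 mM min⁻¹, which is 1000 min⁻¹ per enzyme charged, and with 10 µM of free enzyme at the same conversion it is lower, at 779 min⁻¹.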